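**Plan**

- Retrosynthetic cuts, in order: the acyl–O bond of the ester at C1′; the two O–CH3 bonds masking the C5 and C8 hydroxyls; the C4 carbonyl oxygen (back to a 1-naphthol) and the aromaticity of ring A (back to a 1,4-oxygen bridge); C1–C8a and C4–C4a together; last C3′=C4′ and C1′–C2′ of the side chain.
- Enabling feature: the fusion carbons C4a and C8a of ring B (C4a, C5–C8, C8a) each have an oxygen-bearing neighbour (C5, C8), so ring B is a symmetric 3,6-dialkoxybenzyne. C1–C2–C3–C4 of ring A, with the side chain on C2, is a 3-substituted furan whose oxygen ends up as the C1 carbonyl oxygen.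
- Forward: the side chain is built on furan-3-carbaldehyde (allylation, silylation, cross-metathesis), ring A is closed by aryne–furan [4+2] cycloaddition, and bridge opening, naphthol oxidation, silyl-to-ester exchange and demethylation finish the target.
- Stereochemistry: the only stereocentre, C1′ (S), is set in step 1 by reagent-controlled allylboration and no later step breaks a bond to it; the bridgehead centres of the cycloadduct are erased on aromatisation.

Key step: step 4

Remark: the (+)-α-pinene-derived allylborane is assumed to attack furan-3-carbaldehyde on the same (Si) face as benzaldehyde; the target is written as the 2-substituted 5,8-dihydroxy-1,4-dione tautomer of the naphthazarin.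

**Route**

Step 1
Reactants: 1 furan-3-carbaldehyde; 2 B-allyldiisopinocampheylborane derived from (+)-α-pinene, dIpc2B(allyl) (commercial solution in pentane)
Product: 4 (S)-1-(furan-3-yl)but-3-en-1-ol, via diisopinocampheylborinate ester 3 (not isolated)
Conditions: Et2O, −78 °C; then 3 M NaOH, 30% H2O2, 0 °C to rt
Reagents that add atoms: none
Why: Brown asymmetric allylboration, in which the allyl group is delivered through a closed chair (Zimmerman–Traxler) transition state whose (+)-α-pinene-derived isopinocampheyl groups expose the Si face of the aldehyde, so C1′ should form with S configuration under reagent control before alkaline H2O2 releases the alcohol from borinate 3.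

Step 2
Reactants: 4 (S)-1-(furan-3-yl)but-3-en-1-ol
Product: 5 (S)-tert-butyl{[1-(furan-3-yl)but-3-en-1-yl]oxy}dimethylsilane
Conditions: TBSCl, imidazole, DMF, rt
Reagents that add atoms: tert-butyldimethylsilyl chloride (TBSCl), CC(C)(C)[Si](C)(C)Cl
Why: Standard imidazole-mediated O-silylation of a secondary alcohol, giving an ether with no acidic proton for the amide base of step 4 and leaving the stereocentre untouched.

Step 3
Reactants: 5 (S)-tert-butyl{[1-(furan-3-yl)but-3-en-1-yl]oxy}dimethylsilane; 6 2-methylbut-2-ene
Product: 7 (S)-tert-butyl{[1-(furan-3-yl)-4-methylpent-3-en-1-yl]oxy}dimethylsilane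
Conditions: second-generation Grubbs catalyst RuCl2(=CHPh)(PCy3)(H2IMes) (5 mol %), neat 2-methylbut-2-ene, 35 °C, sealed vessel
Reagents that add atoms: none
Why: Olefin cross-metathesis of the terminal alkene with a large excess of 2-methylbut-2-ene exchanges =CH2 for =CMe2 with loss of propene, and the trisubstituted product, the furan and the silyl ether should be inert to the ruthenium carbene.

Step 4
Reactants: 7 (S)-tert-butyl{[1-(furan-3-yl)-4-methylpent-3-en-1-yl]oxy}dimethylsilane; 8 2-bromo-1,4-dimethoxybenzene
Product: 11 2-[(S)-1-(tert-butyldimethylsilyloxy)-4-methylpent-3-enyl]-5,8-dimethoxy-1,4-dihydro-1,4-epoxynaphthalene as both bridgehead diastereomers, via (2-bromo-3,6-dimethoxyphenyl)lithium 9 (not isolated), via 3,6-dimethoxybenzyne 10 (not isolated)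
Conditions: LiN(iPr)2 (3 equiv) added to 7 (1 equiv) and 8 (3 equiv), THF, −78 °C to rt
Reagents that add atoms: none
Why: LiN(iPr)2 removes the proton of 8 that lies between bromine and methoxy, aryllithium 9 expels LiBr on warming, and the strained triple bond of aryne 10 is captured by the furan of 7 across its 2- and 5-positions in a concerted suprafacial [4+2] cycloaddition. The closest known reaction type is the aryne–furan Diels–Alder reaction that gives 1,4-epoxy-1,4-dihydronaphthalenes, which is established for this aryne with furan itself. Ring A (C1–C2–C3–C4–C4a–C8a) closes by intermolecular [4+2] annulation, both ring bonds C1–C8a and C4–C4a forming in one event while the furan oxygen stays as the 1,4-bridge. The two bridgeheads become stereocentres, held cis by the bicycle but uncontrolled relative to C1′, which does not matter because step 5 flattens both; C1′ is a spectator and keeps its S configuration. No regiocontrol is needed, since each aryne carbon has a methoxy-bearing neighbour and the two orientations are one compound. The chemoselectivity needed is diene capture ahead of an ene reaction at the prenyl alkene and ahead of amine or aryllithium addition to the aryne; it should be secured by the much higher aryne affinity of the furan and by the threefold excess of 8 and base, while the silyl ether offers the base no acidic or ionisable site.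

Step 5
Reactants: 11 2-[(S)-1-(tert-butyldimethylsilyloxy)-4-methylpent-3-enyl]-5,8-dimethoxy-1,4-dihydro-1,4-epoxynaphthalene
Product: 12 2-[(S)-1-(tert-butyldimethylsilyloxy)-4-methylpent-3-enyl]-5,8-dimethoxynaphthalen-1-ol
Conditions: Cu(OTf)2 (5 mol %), ClCH2CH2Cl, 0 °C to rt
Reagents that add atoms: none
Why: Lewis-acid-catalysed isomerisation of a 1,4-epoxy-1,4-dihydronaphthalene to a 1-naphthol, in which the C4–O bond should ionise preferentially because the resulting cation is benzylic and allylic with its more substituted terminus at C2, and proton loss from C1 then aromatises ring A with the oxygen left on C1 and erases both bridgehead centres without touching C1′; the sense of the opening is in any case not critical, since C1 and C4 both become carbonyl carbons in step 6.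

Step 6
Reactants: 12 2-[(S)-1-(tert-butyldimethylsilyloxy)-4-methylpent-3-enyl]-5,8-dimethoxynaphthalen-1-ol
Product: 13 2-[(S)-1-(tert-butyldimethylsilyloxy)-4-methylpent-3-enyl]-5,8-dimethoxynaphthalene-1,4-dione
Conditions: Fremy's salt (KSO3)2NO (2.5 equiv), aq. KH2PO4, acetone, rt
Reagents that add atoms: potassium nitrosodisulfonate (Fremy's salt), [K+].[K+].[O]N(S(=O)(=O)[O-])S(=O)(=O)[O-]
Why: Teuber oxidation, in which the nitroxide abstracts the phenolic hydrogen, a second equivalent adds at the free para position C4 and loss of imidodisulfonate gives the p-quinone, while the methyl ethers, the silyl ether and the prenyl alkene should be safe because the reagent needs a free phenol.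

Step 7
Reactants: 13 2-[(S)-1-(tert-butyldimethylsilyloxy)-4-methylpent-3-enyl]-5,8-dimethoxynaphthalene-1,4-dione
Product: 14 2-[(S)-1-hydroxy-4-methylpent-3-enyl]-5,8-dimethoxynaphthalene-1,4-dione
Conditions: HF·pyridine, THF/pyridine, 0 °C to rt
Reagents that add atoms: none
Why: Fluoride-driven Si–O cleavage under weakly acidic conditions, chosen over Bu4NF because quinones are base-sensitive; only the Si–O bond breaks, so C1′ keeps its configuration.

Step 8
Reactants: 14 2-[(S)-1-hydroxy-4-methylpent-3-enyl]-5,8-dimethoxynaphthalene-1,4-dione; 15 3-methylbut-2-enoic acid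
Product: 16 (S)-1-(5,8-dimethoxy-1,4-dioxo-1,4-dihydronaphthalen-2-yl)-4-methylpent-3-en-1-yl 3-methylbut-2-enoate
Conditions: DCC, DMAP (cat.), CH2Cl2, 0 °C to rt
Reagents that add atoms: none
Why: Steglich esterification, in which the acid is activated as the O-acylisourea and N-acylpyridinium and acylates the hydroxyl oxygen, so the C1′–O bond and its configuration are retained, as in the known side-chain acylation of hydroxyalkyl naphthoquinones of this family.

Step 9
Reactants: 16 (S)-1-(5,8-dimethoxy-1,4-dioxo-1,4-dihydronaphthalen-2-yl)-4-methylpent-3-en-1-yl 3-methylbut-2-enoate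
Product: 18 alkannin β,β-dimethylacrylate [(S)-1-(5,8-dihydroxy-1,4-dioxo-1,4-dihydronaphthalen-2-yl)-4-methylpent-3-en-1-yl 3-methylbut-2-enoate], via 2-substituted naphthalene-1,4,5,8-tetraone 17 (not isolated)
Conditions: AgO (4 equiv), 6 M HNO3, 1,4-dioxane, rt, 5 min; then aq. Na2S2O4, Et2O, rt, work-up in air
Reagents that add atoms: water, O
Why: Oxidative demethylation of a p-dimethoxyarene with AgO in nitric acid, in which two-electron oxidation with water adding at the two ipso carbons and loss of methanol gives diquinone 17, which dithionite reduces by two electrons to the naphthazarin; this reagent pair is precedented for 5,8-dimethoxy-1,4-naphthoquinones with acyloxyalkyl side chains, and the ester, the alkenes and C1′ should survive the short contact.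

**Compound list**

1 | furan-3-carbaldehyde | O=Cc1ccoc1 | starting material
2 | B-allyldiisopinocampheylborane from (+)-α-pinene, dIpc2B(allyl) | C=CCB([C@@H]1C[C@@H]2C[C@H]([C@H]1C)C2(C)C)[C@@H]1C[C@@H]2C[C@H]([C@H]1C)C2(C)C | starting material
3 | (S)-1-(furan-3-yl)but-3-en-1-yl diisopinocampheylborinate | C=CC[C@H](OB([C@@H]1C[C@@H]2C[C@H]([C@H]1C)C2(C)C)[C@@H]1C[C@@H]2C[C@H]([C@H]1C)C2(C)C)c1ccoc1 | intermediate (not isolated)
4 | (S)-1-(furan-3-yl)but-3-en-1-ol | C=CC[C@H](O)c1ccoc1 | intermediate
5 | (S)-tert-butyl{[1-(furan-3-yl)but-3-en-1-yl]oxy}dimethylsilane | C=CC[C@H](O[Si](C)(C)C(C)(C)C)c1ccoc1 | intermediate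
6 | 2-methylbut-2-ene | CC=C(C)C | starting material
7 | (S)-tert-butyl{[1-(furan-3-yl)-4-methylpent-3-en-1-yl]oxy}dimethylsilane | CC(C)=CC[C@H](O[Si](C)(C)C(C)(C)C)c1ccoc1 | intermediate
8 | 2-bromo-1,4-dimethoxybenzene | COc1ccc(OC)c(Br)c1 | starting material
9 | (2-bromo-3,6-dimethoxyphenyl)lithium | [Li]c1c(OC)ccc(OC)c1Br | intermediate (not isolated)
10 | 3,6-dimethoxybenzyne | COC1=CC=C(OC)C#C1 | intermediate (not isolated)
11 | 2-[(S)-1-(tert-butyldimethylsilyloxy)-4-methylpent-3-enyl]-5,8-dimethoxy-1,4-dihydro-1,4-epoxynaphthalene (both bridgehead diastereomers) | CC(C)=CC[C@H](O[Si](C)(C)C(C)(C)C)C1=CC2OC1c1c(OC)ccc(OC)c12 | intermediate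
12 | 2-[(S)-1-(tert-butyldimethylsilyloxy)-4-methylpent-3-enyl]-5,8-dimethoxynaphthalen-1-ol | CC(C)=CC[C@H](O[Si](C)(C)C(C)(C)C)c1ccc2c(OC)ccc(OC)c2c1O | intermediate
13 | 2-[(S)-1-(tert-butyldimethylsilyloxy)-4-methylpent-3-enyl]-5,8-dimethoxynaphthalene-1,4-dione | CC(C)=CC[C@H](O[Si](C)(C)C(C)(C)C)C1=CC(=O)c2c(OC)ccc(OC)c2C1=O | intermediate
14 | 2-[(S)-1-hydroxy-4-methylpent-3-enyl]-5,8-dimethoxynaphthalene-1,4-dione | CC(C)=CC[C@H](O)C1=CC(=O)c2c(OC)ccc(OC)c2C1=O | intermediate
15 | 3-methylbut-2-enoic acid | CC(C)=CC(=O)O | starting material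
16 | (S)-1-(5,8-dimethoxy-1,4-dioxo-1,4-dihydronaphthalen-2-yl)-4-methylpent-3-en-1-yl 3-methylbut-2-enoate | CC(C)=CC[C@H](OC(=O)C=C(C)C)C1=CC(=O)c2c(OC)ccc(OC)c2C1=O | intermediate
17 | (S)-4-methyl-1-(1,4,5,8-tetraoxo-1,4,5,8-tetrahydronaphthalen-2-yl)pent-3-en-1-yl 3-methylbut-2-enoate | CC(C)=CC[C@H](OC(=O)C=C(C)C)C1=CC(=O)C2=C(C1=O)C(=O)C=CC2=O | intermediate (not isolated)
18 | alkannin β,β-dimethylacrylate | CC(C)=CC[C@H](OC(=O)C=C(C)C)C1=CC(=O)c2c(O)ccc(O)c2C1=O | target

**Count and risks**

Total steps: 9. Longest linear sequence: 9 steps (1 to 18); compounds 2, 6, 8 and 15 are bought.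

Steps most likely to fail:

Step 9. The carbonyl-deactivated dimethoxy ring may be oxidised only slowly, giving the nitric acid/AgO medium time to degrade the prenyl alkene and the dienoate, or diquinone 17 may be hydrated before it is reduced. The fallback sets out from 7 and returns at 18; it carries the phenol oxygens as methoxymethyl acetals so that the last step is a hydrolysis and not an oxidation. Commercial 2-bromobenzene-1,4-diol with MOMCl/iPr2NEt should give 2-bromo-1,4-bis(methoxymethoxy)benzene F1. LiN(iPr)2 converts it through [2-bromo-3,6-bis(methoxymethoxy)phenyl]lithium F2 into 3,6-bis(methoxymethoxy)benzyne F3, which 7 traps as the bis(methoxymethoxy) cycloadduct F4. Neutral isomerisation with [RuCl2(CO)3]2, which should spare the acetals, is expected to give the naphthol F5, Fremy's salt the silyloxy quinone F6, HF·pyridine the hydroxy quinone F7, and Steglich esterification with 15 the ester F8. Dilute HCl in MeOH/THF at rt then removes the two peri-chelated acetals and gives 18.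

Step 5. Under the Lewis acid the silyloxy group at C1′, which becomes ortho-hydroxybenzylic in 12, may ionise (quinone-methide formation with loss of configuration, or capture by the prenyl alkene), or the prenyl alkene may be protonated. The fallback sets out from 11 and returns at 12; it replaces the cationic opening by a transition-metal-catalysed isomerisation with [RuCl2(CO)3]2 (or [Rh(CO)2Cl]2) in ClCH2CH2Cl at 60 °C. This is a known neutral route from 7-oxabenzonorbornadienes to 1-naphthols, thought to proceed by metal insertion into the strained allylic C–O bond followed by β-hydride elimination and tautomerisation, so no free carbocation should form next to C1′. It makes no new compound.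

Step 4. The aryne may be intercepted by diisopropylamine or by aryllithium 9 faster than by the limiting furan, so that 7 is returned unchanged. The fallback sets out from 8 and returns at 11; it generates the same aryne with no amine in the flask. 8 is lithiated with LiN(iPr)2 at −78 °C, quenched with BrCl2CCCl2Br and purified to give 2,3-dibromo-1,4-dimethoxybenzene F9. F9 and 7 in toluene are then treated with n-BuLi at −78 °C and warmed; bromine–lithium exchange gives 9, which collapses to 10 and is trapped as 11.

**Further compounds**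

F1 | step 9 | 2-bromo-1,4-bis(methoxymethoxy)benzene | COCOc1ccc(OCOC)c(Br)c1
F2 | step 9 | [2-bromo-3,6-bis(methoxymethoxy)phenyl]lithium | [Li]c1c(OCOC)ccc(OCOC)c1Br
F3 | step 9 | 3,6-bis(methoxymethoxy)benzyne | COCOC1=CC=C(OCOC)C#C1
F4 | step 9 | 2-[(S)-1-(tert-butyldimethylsilyloxy)-4-methylpent-3-enyl]-5,8-bis(methoxymethoxy)-1,4-dihydro-1,4-epoxynaphthalene | CC(C)=CC[C@H](O[Si](C)(C)C(C)(C)C)C1=CC2OC1c1c(OCOC)ccc(OCOC)c12
F5 | step 9 | 2-[(S)-1-(tert-butyldimethylsilyloxy)-4-methylpent-3-enyl]-5,8-bis(methoxymethoxy)naphthalen-1-ol | CC(C)=CC[C@H](O[Si](C)(C)C(C)(C)C)c1ccc2c(OCOC)ccc(OCOC)c2c1O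
F6 | step 9 | 2-[(S)-1-(tert-butyldimethylsilyloxy)-4-methylpent-3-enyl]-5,8-bis(methoxymethoxy)naphthalene-1,4-dione | CC(C)=CC[C@H](O[Si](C)(C)C(C)(C)C)C1=CC(=O)c2c(OCOC)ccc(OCOC)c2C1=O
F7 | step 9 | 2-[(S)-1-hydroxy-4-methylpent-3-enyl]-5,8-bis(methoxymethoxy)naphthalene-1,4-dione | CC(C)=CC[C@H](O)C1=CC(=O)c2c(OCOC)ccc(OCOC)c2C1=O
F8 | step 9 | (S)-1-[5,8-bis(methoxymethoxy)-1,4-dioxo-1,4-dihydronaphthalen-2-yl]-4-methylpent-3-en-1-yl 3-methylbut-2-enoate | CC(C)=CC[C@H](OC(=O)C=C(C)C)C1=CC(=O)c2c(OCOC)ccc(OCOC)c2C1=O
F0 | step 5 | none | none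
F9 | step 4 | 2,3-dibromo-1,4-dimethoxybenzene | COc1ccc(OC)c(Br)c1Br
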